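**Strategy.** The route rests on disconnecting the C4–C5 bond of ring A (C10, C1–C5) in the fully assembled spiro-linked dimer. The key step, an intramolecular reductive Heck cyclisation, joins the C5 alkenyl triflate to the isopropenyl terminus of a chain on C10. It exploits the quaternary C4 with its two methyl groups next to ring-fusion carbon C5: ring A is closed, C4 is created and the alkene CH2 becomes the second methyl group in one operation. The precursor already holds rings B and C, the spiro dihydrofuran and the whole lower tricycle. Hydrogen-atom-transfer hydrogenation then sets the trans A/B fusion, and catechol oxidation unveils the quinone methide.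

Key step: step 22

Remark on locants: abietane numbering is used. The upper half is unprimed (ring A = C1–C5, C10; ring B = C5–C10; ring C = C8, C9, C11–C14; ring D = O, C14, C8, C7, C14'). The lower 20-nor half is primed, and the spiro carbon is C14'.
Remark on the chemistry: the sense of induction of the chiral catalyst in step 5 is assumed as stated; if it proves mismatched, its enantiomer is used. In steps 14 and 18 whichever catalyst enantiomer delivers the drawn product is taken.
Remark on materials: compounds 1, 3, 8, 20, 25 and 27 are taken as commercial.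

Step 1
Reactants: 1 3-ethoxycyclohex-2-en-1-one
Product: 2 3-ethoxy-6,6-dimethylcyclohex-2-en-1-one
Conditions: LiN(iPr)2, THF, −78 °C, then MeI; second cycle LiN(iPr)2, MeI, −78 to 0 °C (one flask)
Reagents that add atoms: iodomethane, CI
Why: Kinetic α'-deprotonation of the vinylogous ester and two successive enolate methylations (Stork–Danheiser-type alkylation) place both methyl groups on C6, the only enolisable position.

Step 2
Reactants: 2 3-ethoxy-6,6-dimethylcyclohex-2-en-1-one; 3 ethyl vinyl ether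
Product: 6 3-acetyl-4,4-dimethylcyclohex-2-en-1-one, via 1-ethoxyvinyllithium 4 (not isolated), via carbinol adduct 5 (not isolated)
Conditions: 3, t-BuLi, THF, −78 to 0 °C; then 2, −78 °C; then 2 M HCl, THF, rt
Reagents that add atoms: water, O
Why: 1,2-Addition of the acyl-anion equivalent to the hindered ketone, then acid hydrolysis of both enol ethers with allylic transposition (Stork–Danheiser sequence), puts the acetyl group on the carbon next to the gem-dimethyl carbon.

Step 3
Reactants: 6 3-acetyl-4,4-dimethylcyclohex-2-en-1-one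
Product: 7 1-(tert-butyldimethylsilyloxy)-3-[1-(tert-butyldimethylsilyloxy)vinyl]-4,4-dimethylcyclohexa-1,3-diene
Conditions: TBSOTf, Et3N, CH2Cl2, 0 °C
Reagents that add atoms: tert-butyldimethylsilyl triflate, CC(C)(C)[Si](C)(C)OS(=O)(=O)C(F)(F)F
Why: Soft enolisation with silyl triflate and amine converts both ketones into silyl enol ethers; the acetyl methyl and the C2 methylene are the only enolisable sites, so one exocyclic 2-silyloxy-1,3-diene results.

Step 4
Reactants: 7 bis(silyl) dienol ether; 8 3-isopropylcatechol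
Product: 11 9-(tert-butyldimethylsilyloxy)-2-isopropyl-8,8-dimethyl-7,8-dihydrophenanthrene-3,4,5(6H)-trione, via 3-isopropyl-1,2-benzoquinone 9 (not isolated), via Diels–Alder adduct 10 (not isolated)
Conditions: 8 (3.2 equiv), Ag2O, MgSO4, Et2O, rt, filter; add to 7, CH2Cl2, rt; then 0.5 M HCl, THF, 0 °C
Reagents that add atoms: none
Why: Normal-demand Diels–Alder reaction of the exocyclic 2-silyloxydiene with the unsubstituted C=C of the ortho-quinone (CH2 terminus to the quinone carbon β to the C11' carbonyl; the in-ring diene is blocked at its neopentyl terminus), then enolisation, dehydrogenation of ring B' and of the catechol by excess quinone and mild hydrolysis of the remaining silyl enol ether, gives the aromatic ring B' with the aryl silyl ether intact; no stereocentre survives.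

Step 5
Reactants: 11 quinone ketone
Product: 13 (S)-9-(tert-butyldimethylsilyloxy)-5-hydroxy-2-isopropyl-8,8-dimethyl-5,6,7,8-tetrahydrophenanthrene-3,4-dione, via catechol alcohol 12 (not isolated)
Conditions: RuCl[(S,S)-TsDPEN](p-cymene) (2 mol %), HCO2H/Et3N (5:2), DMF, 30 °C; then Ag2O, Et2O, rt
Reagents that add atoms: none
Why: Asymmetric transfer hydrogenation of the aryl ketone by the ruthenium–diamine hydride (the quinone is reduced first and reoxidised by Ag2O on work-up); the (S,S)-ligand should deliver the (S)-benzylic alcohol by analogy with 1-tetralone.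

Step 6
Reactants: 13 quinone alcohol
Product: 14 (S)-5,9-bis(tert-butyldimethylsilyloxy)-2-isopropyl-8,8-dimethyl-5,6,7,8-tetrahydrophenanthrene-3,4-dione
Conditions: TBSCl, imidazole, DMF, rt
Reagents that add atoms: tert-butyldimethylsilyl chloride, CC(C)(C)[Si](C)(C)Cl
Why: Standard silylation of the secondary benzylic alcohol; C1' is not touched.

Step 7
Reactants: 8 3-isopropylcatechol
Product: 15 1,2-bis(benzyloxy)-3-isopropylbenzene
Conditions: BnBr, K2CO3, DMF, 60 °C
Reagents that add atoms: benzyl bromide, BrCc1ccccc1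
Why: Williamson etherification of both phenols.

Step 8
Reactants: 15 1,2-bis(benzyloxy)-3-isopropylbenzene
Product: 16 1,2-bis(benzyloxy)-4-bromo-3-isopropylbenzene
Conditions: NBS, MeCN, 0 °C
Reagents that add atoms: N-bromosuccinimide, O=C1CCC(=O)N1Br
Why: Electrophilic aromatic bromination should go para to the outer benzyloxy group (O11), the central one being twisted out of conjugation as in 2,3-dialkoxytoluenes; this is C14, next to the isopropyl group.

Step 9
Reactants: 16 aryl bromide
Product: 19 3,4-bis(benzyloxy)-2-isopropylphenol, via aryllithium 17 (not isolated), via dimethyl arylboronate 18 (not isolated)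
Conditions: n-BuLi, THF, −78 °C; B(OMe)3, −78 °C to rt; H2O2, NaOH, H2O, 0 °C
Reagents that add atoms: hydrogen peroxide, OO
Why: Bromine–lithium exchange, borylation and oxidative C–B cleavage turn the bromide into the phenol at the same position.

Step 10
Reactants: 19 3,4-bis(benzyloxy)-2-isopropylphenol; 20 ethyl vinyl ketone
Product: 21 1-[4,5-bis(benzyloxy)-2-hydroxy-3-isopropylphenyl]pentan-3-one
Conditions: 20, Sc(OTf)3 (5 mol %), CH2Cl2, rt
Reagents that add atoms: none
Why: Lewis-acid-catalysed Friedel–Crafts conjugate addition of the phenol to the enone occurs at C8, the only free position ortho to the hydroxyl group (the product equilibrates with its cyclic hemiketal).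

Step 11
Reactants: 21 hydroxyaryl pentanone
Product: 22 1-[4,5-bis(benzyloxy)-2-(tert-butyldimethylsilyloxy)-3-isopropylphenyl]pentan-3-one
Conditions: TBSCl, imidazole, DMF, rt
Reagents that add atoms: tert-butyldimethylsilyl chloride, CC(C)(C)[Si](C)(C)Cl
Why: Silylation traps the open-chain phenol tautomer and protects O14 for the following steps.

Step 12
Reactants: 22 silyl ether
Product: 23 1-[4,5-bis(benzyloxy)-6-bromo-2-(tert-butyldimethylsilyloxy)-3-isopropylphenyl]pentan-3-one
Conditions: NBS, MeCN, 0 °C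
Reagents that add atoms: N-bromosuccinimide, O=C1CCC(=O)N1Br
Why: Electrophilic bromination at C9, the only remaining aromatic C–H of the electron-rich ring.

Step 13
Reactants: 23 bromo ketone
Product: 24 (±)-7,8-bis(benzyloxy)-5-(tert-butyldimethylsilyloxy)-6-isopropyl-1-methyl-3,4-dihydronaphthalen-2(1H)-one
Conditions: Pd(OAc)2 (5 mol %), XPhos (10 mol %), K3PO4, toluene, 80 °C
Reagents that add atoms: none
Why: Palladium-catalysed intramolecular ketone α-arylation closes ring B; only the ethyl-side α-carbon can form a six-membered ring, giving the 1-methyl-2-tetralone (racemic at the enolisable C10).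

Step 14
Reactants: 24 1-methyl-2-tetralone; 25 allyl acetate
Product: 26 (R)-1-allyl-7,8-bis(benzyloxy)-5-(tert-butyldimethylsilyloxy)-6-isopropyl-1-methyl-3,4-dihydronaphthalen-2(1H)-one
Conditions: 25, [Pd(C3H5)Cl]2 (2.5 mol %), trans-N,N'-cyclohexane-1,2-diylbis[2-(diphenylphosphino)benzamide] (7.5 mol %, enantiomer chosen for the C10 configuration), Cs2CO3, DME, rt
Reagents that add atoms: none
Why: Tsuji–Trost asymmetric allylic alkylation of the stabilised benzylic enolate; the chiral diphosphine–allylpalladium complex differentiates the enolate faces and sets the quaternary C10 as R.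

Step 15
Reactants: 26 allyl tetralone; 27 2-bromopropene
Product: 29 (R)-7,8-bis(benzyloxy)-5-(tert-butyldimethylsilyloxy)-6-isopropyl-1-methyl-1-(4-methylpent-4-en-1-yl)-3,4-dihydronaphthalen-2(1H)-one, via B-alkyl-9-borabicyclononane 28 (not isolated)
Conditions: 9-BBN, THF, 0 °C to rt; then 27, Pd(dppf)Cl2 (5 mol %), K3PO4, H2O, DMF, rt
Reagents that add atoms: none
Why: Anti-Markovnikov hydroboration of the terminal alkene (the neopentyl ketone is too hindered for 9-BBN) and B-alkyl Suzuki–Miyaura coupling install the isopropenyl terminus; C10 is untouched.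

Step 16
Reactants: 29 chain-extended tetralone
Product: 30 (R)-7,8-bis(benzyloxy)-5-(tert-butyldimethylsilyloxy)-6-isopropyl-1-methyl-1-(4-methylpent-4-en-1-yl)naphthalen-2(1H)-one
Conditions: DDQ, dioxane, rt
Reagents that add atoms: none
Why: DDQ dehydrogenation: hydride abstraction from the electron-rich benzylic C7 and loss of the C6 proton give the conjugated enone, and the quaternary C10 prevents aromatisation.

Step 17
Reactants: 30 silyl-protected enone
Product: 31 (R)-7,8-bis(benzyloxy)-5-hydroxy-6-isopropyl-1-methyl-1-(4-methylpent-4-en-1-yl)naphthalen-2(1H)-one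
Conditions: Bu4NF, AcOH, THF, 0 °C
Reagents that add atoms: none
Why: Buffered fluoride cleaves the aryl silyl ether and frees O14–H for acid activation and for the later ring D closure.

Step 18
Reactants: 31 hydroxy enone; 14 lower quinone
Product: 33 Friedel–Crafts adduct (7R,10R,1'S), via naphthalene-1,2-diol 32 (not isolated)
Conditions: 14, Na2S2O4, EtOAc/H2O, rt; then 31, 3,3'-bis(2,4,6-triisopropylphenyl)-1,1'-binaphthyl-2,2'-diyl hydrogen phosphate (10 mol %, matched enantiomer), toluene, 4 Å MS, 40 °C, under Ar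
Reagents that add atoms: none
Why: Dithionite reduces the quinone to the electron-rich diol, whose C14' (para to O11'–H) adds to C7 of the acid-activated 2-hydroxyaryl enone in a phosphoric-acid-catalysed Friedel–Crafts conjugate addition; attack anti to the larger C10 substituent (the pentenyl chain), reinforced by the matched chiral acid, sets C7 as R.

Step 19
Reactants: 33 Friedel–Crafts adduct
Product: 35 spiro ether ketone (7S,10R,14'R,1'S), via ortho-quinone 34 (not isolated)
Conditions: Ag2O, Na2SO4, CH2Cl2, rt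
Reagents that add atoms: none
Why: Ag2O oxidises only the catechol to the ortho-quinone, and O14–H then adds to C14' in a 5-exo-trig oxa-Michael spirocyclisation that closes ring D; C14' should be set as R because the isopropyl-bearing C13' takes the face of ring D on the side of H7, away from C6 (the C7 descriptor changes only through priorities).

Step 20
Reactants: 35 spiro ether ketone
Product: 36 12'-O-silyl enol ether of 35
Conditions: TBSOTf, 2,6-lutidine, CH2Cl2, −78 °C
Reagents that add atoms: tert-butyldimethylsilyl triflate, CC(C)(C)[Si](C)(C)OS(=O)(=O)C(F)(F)F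
Why: O-Silylation of the acidic enol under non-equilibrating conditions masks the diosphenol and blocks retro-oxa-Michael opening, which locks C14'.

Step 21
Reactants: 36 silyl enol ether ketone
Product: 37 C5=C6 alkenyl triflate
Conditions: NaN(SiMe3)2, THF, −78 °C; then N-(5-chloropyridin-2-yl)bis(trifluoromethanesulfonyl)imide, −78 °C
Reagents that add atoms: N-(5-chloropyridin-2-yl)bis(trifluoromethanesulfonyl)imide, Clc1ccc(nc1)N(S(=O)(=O)C(F)(F)F)S(=O)(=O)C(F)(F)F
Why: Kinetic deprotonation at C6, the only hydrogen-bearing α-position of the C5 ketone, and O-triflation at low temperature (fast enough to outrun retro-Michael cleavage of the C7–C14' bond) give the enol triflate.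

Step 22
Reactants: 37 alkenyl triflate
Product: 38 ring-A-closed 5(6)-alkene (7S,10S,14'R,1'S)
Conditions: Pd(OAc)2 (10 mol %), PPh3 (25 mol %), HCO2H, Et3N, DMF, 60 °C
Reagents that add atoms: none
Why: Zerovalent palladium inserts into the C5–OTf bond, the alkenylpalladium adds across the 1,1-disubstituted C4=C19 alkene, and the resulting neopentyl alkylpalladium, which has no β-hydrogen, is intercepted by formate (decarboxylation, C–H reductive elimination), so that C19 becomes the second methyl group on C4. The closest known reaction type is the intramolecular reductive Heck cyclisation that builds all-carbon quaternary centres. Ring A is closed by 6-exo-trig carbopalladation (C4–C5 bond); 7-endo closure would put palladium on the tertiary carbon and is disfavoured. No stereocentre is created: C4 carries two methyl groups, C5 stays trigonal and is set in step 23, and C10 is untouched (its descriptor changes from R to S only through priorities). The step needs selective oxidative addition at the alkenyl triflate and hydride capture faster than 3-exo cyclisation onto C5=C6; excess formate and the lack of β-hydrogens should secure this, and the silyl enol ether, benzyl ethers and spiro ether are inert.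

Step 23
Reactants: 38 5(6)-alkene
Product: 39 trans-fused protected heptacycle (5S,7S,10S,14'R,1'S)
Conditions: Mn(dpm)3 (20 mol %), PhSiH3, t-BuOOH, i-PrOH, rt
Reagents that add atoms: none
Why: Metal-hydride hydrogen-atom-transfer hydrogenation: hydrogen-atom transfer to C6 gives the tertiary C5 radical, which takes its second hydrogen on the face opposite the axial C10 methyl group and so gives the thermodynamically preferred trans fusion (5S); the tetrasubstituted silyloxy enone is too hindered to react.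

Step 24
Reactants: 39 protected heptacycle
Product: 40 11,12-bis(benzyloxy) triol (5S,7S,10S,14'R,1'S)
Conditions: HF·pyridine, pyridine, THF, 0 °C to rt
Reagents that add atoms: none
Why: Buffered fluoride cleaves the aryl, alkyl and enol silyl ethers without strong base, so the spiro ether cannot open.

Step 25
Reactants: 40 bis(benzyl) ether
Product: 43 target CNP0266922.1, via catechol 41 (not isolated), via 11,12-ortho-quinone 42 (not isolated)
Conditions: H2 (1 atm), Pd/C, EtOAc, rt; filter under Ar; then o-chloranil, Et2O, −20 °C; SiO2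
Reagents that add atoms: none
Why: Hydrogenolysis removes both benzyl ethers, ortho-chloranil oxidises the freed catechol to the 11,12-quinone, and this tautomerises on silica by loss of H7 to the 14-alkoxy para-quinone methide, which erases the temporary C7 stereocentre.

**Compound list**

1 | 3-ethoxycyclohex-2-en-1-one | CCOC1=CC(=O)CCC1 | starting material
2 | 3-ethoxy-6,6-dimethylcyclohex-2-en-1-one | CCOC1=CC(=O)C(C)(C)CC1 | intermediate
3 | ethyl vinyl ether | C=COCC | starting material
4 | 1-ethoxyvinyllithium | [Li]C(=C)OCC | intermediate (not isolated)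
5 | 3-ethoxy-1-(1-ethoxyvinyl)-6,6-dimethylcyclohex-2-en-1-ol (carbinol adduct) | CCOC(=C)C1(O)C=C(OCC)CCC1(C)C | intermediate (not isolated)
6 | 3-acetyl-4,4-dimethylcyclohex-2-en-1-one | CC(=O)C1=CC(=O)CCC1(C)C | intermediate
7 | 1-(tert-butyldimethylsilyloxy)-3-[1-(tert-butyldimethylsilyloxy)vinyl]-4,4-dimethylcyclohexa-1,3-diene | C=C(O[Si](C)(C)C(C)(C)C)C1=CC(O[Si](C)(C)C(C)(C)C)=CCC1(C)C | intermediate
8 | 3-isopropylcatechol | CC(C)c1cccc(O)c1O | starting material
9 | 3-isopropyl-1,2-benzoquinone | CC(C)C1=CC=CC(=O)C1=O | intermediate (not isolated)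
10 | Diels–Alder adduct of 7 and 9 (cis-fused, relative configuration not defined, lost on aromatisation) | CC(C)C1=CC2CC(O[Si](C)(C)C(C)(C)C)=C3C(C(O[Si](C)(C)C(C)(C)C)=CCC3(C)C)C2C(=O)C1=O | intermediate (not isolated)
11 | 9-(tert-butyldimethylsilyloxy)-2-isopropyl-8,8-dimethyl-7,8-dihydrophenanthrene-3,4,5(6H)-trione | CC(C)C1=Cc2cc(O[Si](C)(C)C(C)(C)C)c3c(c2C(=O)C1=O)C(=O)CCC3(C)C | intermediate
12 | (S)-9-(tert-butyldimethylsilyloxy)-2-isopropyl-8,8-dimethyl-5,6,7,8-tetrahydrophenanthrene-3,4,5-triol | CC(C)c1cc2cc(O[Si](C)(C)C(C)(C)C)c3c(c2c(O)c1O)[C@@H](O)CCC3(C)C | intermediate (not isolated)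
13 | (S)-9-(tert-butyldimethylsilyloxy)-5-hydroxy-2-isopropyl-8,8-dimethyl-5,6,7,8-tetrahydrophenanthrene-3,4-dione | CC(C)C1=Cc2cc(O[Si](C)(C)C(C)(C)C)c3c(c2C(=O)C1=O)[C@@H](O)CCC3(C)C | intermediate
14 | (S)-5,9-bis(tert-butyldimethylsilyloxy)-2-isopropyl-8,8-dimethyl-5,6,7,8-tetrahydrophenanthrene-3,4-dione | CC(C)C1=Cc2cc(O[Si](C)(C)C(C)(C)C)c3c(c2C(=O)C1=O)[C@@H](O[Si](C)(C)C(C)(C)C)CCC3(C)C | intermediate
15 | 1,2-bis(benzyloxy)-3-isopropylbenzene | CC(C)c1cccc(OCc2ccccc2)c1OCc1ccccc1 | intermediate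
16 | 1,2-bis(benzyloxy)-4-bromo-3-isopropylbenzene | CC(C)c1c(Br)ccc(OCc2ccccc2)c1OCc1ccccc1 | intermediate
17 | [3,4-bis(benzyloxy)-2-isopropylphenyl]lithium | CC(C)c1c([Li])ccc(OCc2ccccc2)c1OCc1ccccc1 | intermediate (not isolated)
18 | dimethyl [3,4-bis(benzyloxy)-2-isopropylphenyl]boronate | COB(OC)c1ccc(OCc2ccccc2)c(OCc2ccccc2)c1C(C)C | intermediate (not isolated)
19 | 3,4-bis(benzyloxy)-2-isopropylphenol | CC(C)c1c(O)ccc(OCc2ccccc2)c1OCc1ccccc1 | intermediate
20 | ethyl vinyl ketone (pent-1-en-3-one) | CCC(=O)C=C | starting material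
21 | 1-[4,5-bis(benzyloxy)-2-hydroxy-3-isopropylphenyl]pentan-3-one | CCC(=O)CCc1cc(OCc2ccccc2)c(OCc2ccccc2)c(C(C)C)c1O | intermediate
22 | 1-[4,5-bis(benzyloxy)-2-(tert-butyldimethylsilyloxy)-3-isopropylphenyl]pentan-3-one | CCC(=O)CCc1cc(OCc2ccccc2)c(OCc2ccccc2)c(C(C)C)c1O[Si](C)(C)C(C)(C)C | intermediate
23 | 1-[4,5-bis(benzyloxy)-6-bromo-2-(tert-butyldimethylsilyloxy)-3-isopropylphenyl]pentan-3-one | CCC(=O)CCc1c(Br)c(OCc2ccccc2)c(OCc2ccccc2)c(C(C)C)c1O[Si](C)(C)C(C)(C)C | intermediate
24 | (±)-7,8-bis(benzyloxy)-5-(tert-butyldimethylsilyloxy)-6-isopropyl-1-methyl-3,4-dihydronaphthalen-2(1H)-one | CC1C(=O)CCc2c1c(OCc1ccccc1)c(OCc1ccccc1)c(C(C)C)c2O[Si](C)(C)C(C)(C)C | intermediate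
25 | allyl acetate | CC(=O)OCC=C | starting material
26 | (R)-1-allyl-7,8-bis(benzyloxy)-5-(tert-butyldimethylsilyloxy)-6-isopropyl-1-methyl-3,4-dihydronaphthalen-2(1H)-one | C=CC[C@@]1(C)C(=O)CCc2c1c(OCc1ccccc1)c(OCc1ccccc1)c(C(C)C)c2O[Si](C)(C)C(C)(C)C | intermediate
27 | 2-bromopropene | CC(Br)=C | starting material
28 | B-alkyl-9-borabicyclo[3.3.1]nonane from 26 (boron on the terminal carbon of the former allyl group) | B1(C2CCCC1CCC2)CCC[C@@]1(C)C(=O)CCc2c1c(OCc1ccccc1)c(OCc1ccccc1)c(C(C)C)c2O[Si](C)(C)C(C)(C)C | intermediate (not isolated)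
29 | (R)-7,8-bis(benzyloxy)-5-(tert-butyldimethylsilyloxy)-6-isopropyl-1-methyl-1-(4-methylpent-4-en-1-yl)-3,4-dihydronaphthalen-2(1H)-one | C=C(C)CCC[C@@]1(C)C(=O)CCc2c1c(OCc1ccccc1)c(OCc1ccccc1)c(C(C)C)c2O[Si](C)(C)C(C)(C)C | intermediate
30 | (R)-7,8-bis(benzyloxy)-5-(tert-butyldimethylsilyloxy)-6-isopropyl-1-methyl-1-(4-methylpent-4-en-1-yl)naphthalen-2(1H)-one | C=C(C)CCC[C@@]1(C)C(=O)C=Cc2c1c(OCc1ccccc1)c(OCc1ccccc1)c(C(C)C)c2O[Si](C)(C)C(C)(C)C | intermediate
31 | (R)-7,8-bis(benzyloxy)-5-hydroxy-6-isopropyl-1-methyl-1-(4-methylpent-4-en-1-yl)naphthalen-2(1H)-one | C=C(C)CCC[C@@]1(C)C(=O)C=Cc2c1c(OCc1ccccc1)c(OCc1ccccc1)c(C(C)C)c2O | intermediate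
32 | (S)-5,9-bis(tert-butyldimethylsilyloxy)-2-isopropyl-8,8-dimethyl-5,6,7,8-tetrahydrophenanthrene-3,4-diol | CC(C)c1cc2cc(O[Si](C)(C)C(C)(C)C)c3c(c2c(O)c1O)[C@@H](O[Si](C)(C)C(C)(C)C)CCC3(C)C | intermediate (not isolated)
33 | Friedel–Crafts adduct (7R,10R,1'S): upper 2-tetralone (C5 ketone, 14-OH, 11,12-bis(benzyloxy), 13-isopropyl, C10 with methyl and 4-methylpent-4-en-1-yl) bonded through C7 to C14' of diol 32 | C=C(C)CCC[C@@]1(C)C(=O)C[C@H](c2c(C(C)C)c(O)c(O)c3c2cc(O[Si](C)(C)C(C)(C)C)c2c3[C@@H](O[Si](C)(C)C(C)(C)C)CCC2(C)C)c2c(O)c(C(C)C)c(OCc3ccccc3)c(OCc3ccccc3)c21 | intermediate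
34 | 11',12'-ortho-quinone of 33 (7R,10R,1'S) | C=C(C)CCC[C@@]1(C)C(=O)C[C@H](C2=C(C(C)C)C(=O)C(=O)c3c2cc(O[Si](C)(C)C(C)(C)C)c2c3[C@@H](O[Si](C)(C)C(C)(C)C)CCC2(C)C)c2c(O)c(C(C)C)c(OCc3ccccc3)c(OCc3ccccc3)c21 | intermediate (not isolated)
35 | spiro ether ketone (7S,10R,14'R,1'S): O14–C14' bond closed (spiro 2,3-dihydrobenzofuran), lower half 12'-hydroxy-11'-oxo enol, C5 ketone, ring A open | CC(C)c1c2O[C@@]3([C@@H]4c2c(c(OCc2ccccc2)c1OCc1ccccc1)[C@@](C)(CCCC(C)=C)C(=O)C4)C(C(C)C)=C(O)C(=O)c1c3cc(O[Si](C)(C)C(C)(C)C)c2c1[C@@H](O[Si](C)(C)C(C)(C)C)CCC2(C)C | intermediate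
36 | 12'-O-tert-butyldimethylsilyl enol ether of 35 (7S,10R,14'R,1'S) | CC(C)c1c2O[C@@]3([C@@H]4c2c(c(OCc2ccccc2)c1OCc1ccccc1)[C@@](C)(CCCC(C)=C)C(=O)C4)C(C(C)C)=C(O[Si](C)(C)C(C)(C)C)C(=O)c1c3cc(O[Si](C)(C)C(C)(C)C)c2c1[C@@H](O[Si](C)(C)C(C)(C)C)CCC2(C)C | intermediate
37 | C5=C6 alkenyl triflate of 36 (7S,10R,14'R,1'S) | CC(C)c1c2O[C@@]3([C@@H]4c2c(c(OCc2ccccc2)c1OCc1ccccc1)[C@@](C)(CCCC(C)=C)C(OS(=O)(=O)C(F)(F)F)=C4)C(C(C)C)=C(O[Si](C)(C)C(C)(C)C)C(=O)c1c3cc(O[Si](C)(C)C(C)(C)C)c2c1[C@@H](O[Si](C)(C)C(C)(C)C)CCC2(C)C | intermediate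
38 | ring-A-closed 5(6)-alkene (7S,10S,14'R,1'S), 4,4-dimethyl, fully protected | CC(C)c1c2O[C@@]3([C@@H]4c2c(c(OCc2ccccc2)c1OCc1ccccc1)[C@@]1(C)CCCC(C)(C)C1=C4)C(C(C)C)=C(O[Si](C)(C)C(C)(C)C)C(=O)c1c3cc(O[Si](C)(C)C(C)(C)C)c2c1[C@@H](O[Si](C)(C)C(C)(C)C)CCC2(C)C | intermediate
39 | trans-fused protected heptacycle (5S,7S,10S,14'R,1'S) | CC(C)c1c2O[C@@]3([C@@H]4c2c(c(OCc2ccccc2)c1OCc1ccccc1)[C@@]1(C)CCCC(C)(C)[C@@H]1C4)C(C(C)C)=C(O[Si](C)(C)C(C)(C)C)C(=O)c1c3cc(O[Si](C)(C)C(C)(C)C)c2c1[C@@H](O[Si](C)(C)C(C)(C)C)CCC2(C)C | intermediate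
40 | 11,12-bis(benzyloxy) triol (5S,7S,10S,14'R,1'S): 12'-enol, 6'-phenol and 1'-alcohol free | CC(C)c1c2O[C@@]3([C@@H]4c2c(c(OCc2ccccc2)c1OCc1ccccc1)[C@@]1(C)CCCC(C)(C)[C@@H]1C4)C(C(C)C)=C(O)C(=O)c1c3cc(O)c2c1[C@@H](O)CCC2(C)C | intermediate
41 | 11,12-catechol (5S,7S,10S,14'R,1'S) | CC(C)c1c2O[C@@]3([C@@H]4c2c(c(O)c1O)[C@@]1(C)CCCC(C)(C)[C@@H]1C4)C(C(C)C)=C(O)C(=O)c1c3cc(O)c2c1[C@@H](O)CCC2(C)C | intermediate (not isolated)
42 | 11,12-ortho-quinone (5S,7S,10S,14'R,1'S) | CC(C)C1=C2O[C@@]3([C@@H]4C2=C(C(=O)C1=O)[C@@]1(C)CCCC(C)(C)[C@@H]1C4)C(C(C)C)=C(O)C(=O)c1c3cc(O)c2c1[C@@H](O)CCC2(C)C | intermediate (not isolated)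
43 | CNP0266922.1 (5S,10S,14'R,1'S) | CC(C)C1=C2O[C@@]3(C4=C2C(=C(O)C1=O)[C@@]1(C)CCCC(C)(C)[C@@H]1C4)C(C(C)C)=C(O)C(=O)c1c3cc(O)c2c1[C@@H](O)CCC2(C)C | target

**Totals.** Total step count: 25. Longest linear sequence: 19 steps (steps 7–25, from 3-isopropylcatechol 8).

**Steps most likely to fail**

1. Step 18. The intermolecular C7–C14' bond formation may stall because both carbons are flanked by ortho substituents, and the catalyst may fail to reinforce the weak substrate bias at C7. Fallback: the order of the two bond formations is reversed, setting out from 31 and 14. Base-mediated oxa-Michael addition of O14–H of 31 to the free C14' position of quinone 14 (K2CO3 cat., MeCN), with Ag2O reoxidation, should give the 4-aryloxy-1,2-naphthoquinone F1. Dithionite reduction gives the aryloxy naphthalenediol F2. Its C14' (ipso to the aryloxy group, para to O11') then adds to C7 of the tethered enone in a dearomatising 5-exo Michael spirocyclisation (Et3N cat., MeCN), which forms the hindered C–C bond intramolecularly. The route is rejoined at compound 35, so steps 18 and 19 are both replaced.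

2. Step 22. Oxidative addition at the hindered triflate may be slow, or the neopentyl alkylpalladium may cyclise onto C5=C6 before hydride capture and give rearranged products. Fallback: a radical ring closure from ketone 36. Fe(acac)3 and PhSiH3 in EtOH/ethylene glycol transfer a hydrogen atom to the isopropenyl group; the tertiary C4 radical adds to the C5 carbonyl (reductive alkene–ketone coupling) and closes ring A as the cis-fused tertiary carbinol F3. Dehydration (SOCl2, pyridine, 0 °C) can only occur towards C6 and returns to the route at compound 38.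

3. Step 23. Hydrogen-atom transfer may be too slow at the alkene flanked by two quaternary carbons, may also reduce the silyloxy enone of the lower half, or may lose facial selectivity. Fallback: coordinative syn-hydrogenation of 38 with [Ir(cod)(PCy3)(py)]PF6 under H2 in CH2Cl2, which adds both hydrogens from the face opposite the C10 methyl group under steric control. It leads directly to compound 39 and makes no new compound (F0).

**Further compounds**

F1 | step 18 | 4-aryloxy-1,2-naphthoquinone: O14 of enone 31 bonded to C14' of quinone 14 (10R,1'S) | C=C(C)CCC[C@@]1(C)C(=O)C=Cc2c1c(OCc1ccccc1)c(OCc1ccccc1)c(C(C)C)c2OC1=C(C(C)C)C(=O)C(=O)c2c1cc(O[Si](C)(C)C(C)(C)C)c1c2[C@@H](O[Si](C)(C)C(C)(C)C)CCC1(C)C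
F2 | step 18 | aryloxy naphthalene-11',12'-diol from F1 (10R,1'S) | C=C(C)CCC[C@@]1(C)C(=O)C=Cc2c1c(OCc1ccccc1)c(OCc1ccccc1)c(C(C)C)c2Oc1c(C(C)C)c(O)c(O)c2c1cc(O[Si](C)(C)C(C)(C)C)c1c2[C@@H](O[Si](C)(C)C(C)(C)C)CCC1(C)C
F3 | step 22 | cis-fused C5 tertiary carbinol with ring A closed (5-hydroxy, 4,4-dimethyl; C5 configuration immaterial) | CC(C)c1c2O[C@@]3([C@@H]4c2c(c(OCc2ccccc2)c1OCc1ccccc1)[C@@]1(C)CCCC(C)(C)[C@@]1(O)C4)C(C(C)C)=C(O[Si](C)(C)C(C)(C)C)C(=O)c1c3cc(O[Si](C)(C)C(C)(C)C)c2c1[C@@H](O[Si](C)(C)C(C)(C)C)CCC2(C)C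
F0 | step 23 | none | none
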